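(The data stem from a simulated flask with made-up constants, and the scatter is random.)

**The fixed budget.** In a closed flask the charged nucleophile is a fixed budget, so count it in fractions of the electrophile charge.

common to all: electrophile 0.050 M

| run | nucleophile | free base | remark | time |
|---|---|---|---|---|
| south-west | 0.028 M | 0.055 M | run made earlier |  |
| flask | 0.0550 M | 0.0550 M |  | 2.0 min |

south-west run (percent of the electrophile charged)

| time / s | electrophile / % | target / % |
|---|---|---|
| 10.0 | 81.1 | 16.6 |
| 15.0 | 75.1 | 18.5 |
| 20.0 | 72.1 | 21.5 |
| 25.0 | 68.8 | 21.3 |
| 30.0 | 66.3 | 21.9 |
| 40.0 | 62.6 | 22.3 |

(scatter of a reading: 0.5 percentage points)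

- the analysis behind the earlier runs scatters by 0.5 percentage points, standard deviation
- the earlier runs do not show how much of nucleophile is bound; that part of a forecast is a guess

- part of the electrophile that has reacted at 2.0 min
- share of the unused nucleophile that is free and not bound as protonated nucleophile, at 2.0 min

**Early end.** The first south-west reading gives a rate constant of about 0.748 M⁻¹ s⁻¹. So in this flask the time scale of nucleophile against the charged electrophile is about 26.7 s, which is shorter than the asked time. You may therefore reckon this flask from the late end.

**Late end.** The south-west budget was 0.560. By 40.0 s the readings show 37.4% of the electrophile consumed. That gives the spend ratio, electrophile consumed per unit of nucleophile charged, 0.668. This flask has the same charges of electrophile and free base, and its budget is 1.10, so carrying the ratio over puts c at about 73.5%.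

**Weak link.** The ratio was still moving: electrophile fell 3.7 percentage points between 30.0 s and 40.0 s, above the scatter. At 30.0 s the ratio was 0.602, which gives 66.2%. You commit to c between these two. The readings give you no figure for fr.

**The forecast.** It says 70% and 5%, holding that “each reacted electrophile seems to release acid that locks up one nucleophile as its protonated form”.

**The result.** This flask gives 68.9% and 63.0%.

    nucleophile + target → over-reaction product (k = 1.50 M⁻¹ s⁻¹)
    acid set free + free base ⇌ salt of the base, settled at all times (K = 35000 M⁻¹)
    nucleophile + acid set free ⇌ protonated nucleophile, settled at all times (K = 13000 M⁻¹)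
    target ⇌ isomer of the product (K = 1.20, k = 0.00620 s⁻¹)
    electrophile + nucleophile → acid set free + target (k = 1.00 M⁻¹ s⁻¹)

This flask's spend ratio is 0.626, between your two values . At 2.00 min in this flask the step of nucleophile with electrophile uses nucleophile 1.1 times as fast as the step of nucleophile with target, and over-reaction product stands at 37.4%. The forecast parts on fr: at that time in this flask protonated nucleophile is 6.90 × 10⁻⁴ M, far less than salt of the base at 0.0337 M.

**Second flask.** Take a neighbour of this flask, the same but with 0.014 M of nucleophile. Its budget is 0.280, so the ratio gives 16.9% to 18.7%. That flask gives 23.9%.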